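The route rests on removing the chromene-side carbonyl carbon of the propane-1,3-dione as carbon monoxide. One palladium-catalysed three-component carbonylative α-arylation forms both of its C–C bonds, chromene C6–C(=O) and C(=O)–CH2, and so joins two fragments of similar size. Its precursors are a 6-bromo-7-silyloxy-2,2-dimethyl-2H-chromene with no carbon substituent at C6 and the methyl ketone enolate of silylated 4-hydroxy-3-prenylacetophenone. The feature exploited is that C6 lies ortho to the C7 oxygen and para to pyran O1. This linear 1,2,4,5-pattern of the benzo ring is already present in 5-bromo-2,4-dihydroxybenzaldehyde, whose formyl carbon becomes pyran C4 and whose bromine marks the site of the carbonyl.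

Key step: step 5

Remark: the target has no stereocentre and no stereodefined double bond, so it is achiral and no enantiomer has to be chosen; it is drawn as the diketo tautomer, although the chelated enol form should dominate in solution.

Step 1
Reactants: 1 5-bromo-2,4-dihydroxybenzaldehyde
Product: 2 5-bromo-2-hydroxy-4-[(triisopropylsilyl)oxy]benzaldehyde
Conditions: TIPSCl (1.05 equiv), imidazole (2 equiv), CH2Cl2, 0 °C to rt
Reagents that add atoms: chlorotriisopropylsilane (TIPSCl), CC(C)[Si](Cl)(C(C)C)C(C)C
Why: Selective O-silylation should occur at the 4-OH, because the 2-OH is tied up in a hydrogen bond to the formyl group and is much less nucleophilic.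

Step 2
Reactants: 2 5-bromo-2-hydroxy-4-[(triisopropylsilyl)oxy]benzaldehyde; 3 2-methylprop-1-en-1-ylmagnesium bromide
Product: 6 6-bromo-2,2-dimethyl-7-[(triisopropylsilyl)oxy]-2H-chromene, via racemic 4-bromo-2-(1-hydroxy-3-methylbut-2-en-1-yl)-5-[(triisopropylsilyl)oxy]phenol 4 (not isolated), via (6Z)-4-bromo-6-(3-methylbut-2-en-1-ylidene)-3-[(triisopropylsilyl)oxy]cyclohexa-2,4-dien-1-one 5 (not isolated)
Conditions: 3 (2.5 equiv), THF, 0 °C to rt; aq. NH4Cl; crude 4, PPTS (10 mol %), toluene, 80 °C
Reagents that add atoms: none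
Why: Grignard 1,2-addition to the magnesium-chelated salicylaldehyde gives racemic 4, whose acid-catalysed dehydration (assisted by the ortho-OH and para-silyloxy groups) gives vinyl o-quinone methide 5, and 5 closes by oxa-6π electrocyclisation, so the formyl carbon becomes C4, the linear fusion is fixed by the starting material, and the transient stereocentre of 4 is erased.

Step 3
Reactants: 7 1-(4-hydroxy-3-iodophenyl)ethan-1-one
Product: 8 1-{3-iodo-4-[(triisopropylsilyl)oxy]phenyl}ethan-1-one
Conditions: TIPSCl (1.2 equiv), imidazole (2.5 equiv), DMF, rt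
Reagents that add atoms: chlorotriisopropylsilane (TIPSCl), CC(C)[Si](Cl)(C(C)C)C(C)C
Why: Standard imidazole-promoted silylation of the only hydroxyl group masks the phenol against the strong base and the acylpalladium species of step 5.

Step 4
Reactants: 8 1-{3-iodo-4-[(triisopropylsilyl)oxy]phenyl}ethan-1-one; 9 tributyl(3-methylbut-2-en-1-yl)stannane
Product: 10 1-{3-(3-methylbut-2-en-1-yl)-4-[(triisopropylsilyl)oxy]phenyl}ethan-1-one
Conditions: Pd(PPh3)4 (5 mol %), DMF, 90 °C
Reagents that add atoms: none
Why: In this Stille cross-coupling, oxidative addition into the C–I bond, transmetalation of the allylic stannane and reductive elimination at the less substituted allyl terminus should give the linear prenyl arene under neutral conditions that spare the ketone and the silyl ether.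

Step 5
Reactants: 6 6-bromo-2,2-dimethyl-7-[(triisopropylsilyl)oxy]-2H-chromene; 10 1-{3-(3-methylbut-2-en-1-yl)-4-[(triisopropylsilyl)oxy]phenyl}ethan-1-one; 11 carbon monoxide
Product: 14 1-{2,2-dimethyl-7-[(triisopropylsilyl)oxy]-2H-chromen-6-yl}-3-{3-(3-methylbut-2-en-1-yl)-4-[(triisopropylsilyl)oxy]phenyl}propane-1,3-dione, via sodium 1-{3-(3-methylbut-2-en-1-yl)-4-[(triisopropylsilyl)oxy]phenyl}ethen-1-olate 12 (not isolated), via sodium 1,3-diketonate of the product 13 (not isolated)
Conditions: 10, NaHMDS (2.2 equiv), dioxane, rt; then 6, Pd(dba)2 (5 mol %), dppp (6 mol %), CO (1 atm), 80 °C; AcOH quench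
Reagents that add atoms: none
Why: NaHMDS converts 10 into sodium enolate 12, the dppp-ligated Pd(0) inserts into the single C–Br bond of 6, CO 11 inserts into the aryl–Pd bond, and C–C reductive elimination from the acyl(enolate)palladium complex gives the 1,3-diketone, which the second equivalent of base removes at once as the unreactive diketonate 13. The closest known reaction type is the palladium-catalysed carbonylative α-arylation of aryl methyl ketones with aryl bromides or iodides, which is established for electron-rich alkoxy-substituted halides. No ring is closed and no stereocentre is created, so only chemoselectivity has to be secured. CO uptake must outrun direct α-arylation, and the chelating ligand together with the bulky ortho-silyloxy group, which slows aryl–enolate elimination but speeds migratory insertion, favours the acyl pathway. C-acylation at one site only is secured because 10 has a single enolisable position, any enol ester formed by O-acylation is itself an acyl donor towards 12, and 13 is too stabilised to react again. Both phenols are silylated so that no phenoxide can trap the acylpalladium species, and the trisubstituted prenyl and cis-disubstituted pyran alkenes are poor insertion partners that cannot reach the metal intramolecularly.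

Step 6
Reactants: 14 1-{2,2-dimethyl-7-[(triisopropylsilyl)oxy]-2H-chromen-6-yl}-3-{3-(3-methylbut-2-en-1-yl)-4-[(triisopropylsilyl)oxy]phenyl}propane-1,3-dione
Product: 15 glyinflanin C, 1-(7-hydroxy-2,2-dimethyl-2H-chromen-6-yl)-3-[4-hydroxy-3-(3-methylbut-2-en-1-yl)phenyl]propane-1,3-dione
Conditions: TBAF (2.2 equiv), AcOH (2.2 equiv), THF, 0 °C; pH 7 buffer work-up
Reagents that add atoms: none
Why: Fluoride-mediated desilylation cleaves both aryl silyl ethers at low temperature, and the acetic acid buffer keeps the freed C7 phenol and the diketone protonated, so neither cyclodehydration onto the distal carbonyl nor retro-Claisen cleavage should compete and both alkenes stay untouched.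

Compound list
1 | 5-bromo-2,4-dihydroxybenzaldehyde | O=Cc1cc(Br)c(O)cc1O | starting material
2 | 5-bromo-2-hydroxy-4-[(triisopropylsilyl)oxy]benzaldehyde | O=Cc1cc(Br)c(O[Si](C(C)C)(C(C)C)C(C)C)cc1O | intermediate
3 | 2-methylprop-1-en-1-ylmagnesium bromide | CC(C)=C[Mg]Br | starting material
4 | 4-bromo-2-(1-hydroxy-3-methylbut-2-en-1-yl)-5-[(triisopropylsilyl)oxy]phenol (racemic, not isolated) | CC(C)=CC(O)c1cc(Br)c(O[Si](C(C)C)(C(C)C)C(C)C)cc1O | intermediate
5 | (6Z)-4-bromo-6-(3-methylbut-2-en-1-ylidene)-3-[(triisopropylsilyl)oxy]cyclohexa-2,4-dien-1-one (not isolated) | O=C1C=C(O[Si](C(C)C)(C(C)C)C(C)C)C(Br)=C/C1=C/C=C(C)C | intermediate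
6 | 6-bromo-2,2-dimethyl-7-[(triisopropylsilyl)oxy]-2H-chromene | CC1(C)C=Cc2cc(Br)c(O[Si](C(C)C)(C(C)C)C(C)C)cc2O1 | intermediate
7 | 1-(4-hydroxy-3-iodophenyl)ethan-1-one | CC(=O)c1ccc(O)c(I)c1 | starting material
8 | 1-{3-iodo-4-[(triisopropylsilyl)oxy]phenyl}ethan-1-one | CC(=O)c1ccc(O[Si](C(C)C)(C(C)C)C(C)C)c(I)c1 | intermediate
9 | tributyl(3-methylbut-2-en-1-yl)stannane | CCCC[Sn](CCCC)(CCCC)CC=C(C)C | starting material
10 | 1-{3-(3-methylbut-2-en-1-yl)-4-[(triisopropylsilyl)oxy]phenyl}ethan-1-one | CC(=O)c1ccc(O[Si](C(C)C)(C(C)C)C(C)C)c(CC=C(C)C)c1 | intermediate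
11 | carbon monoxide | [C-]#[O+] | starting material
12 | sodium 1-{3-(3-methylbut-2-en-1-yl)-4-[(triisopropylsilyl)oxy]phenyl}ethen-1-olate (not isolated) | [Na+].C=C([O-])c1ccc(O[Si](C(C)C)(C(C)C)C(C)C)c(CC=C(C)C)c1 | intermediate
13 | sodium 1,3-diketonate of 14 (not isolated, drawn as the C2 carbanion form) | [Na+].CC(C)=CCc1cc(C(=O)[CH-]C(=O)c2cc3c(cc2O[Si](C(C)C)(C(C)C)C(C)C)OC(C)(C)C=C3)ccc1O[Si](C(C)C)(C(C)C)C(C)C | intermediate
14 | 1-{2,2-dimethyl-7-[(triisopropylsilyl)oxy]-2H-chromen-6-yl}-3-{3-(3-methylbut-2-en-1-yl)-4-[(triisopropylsilyl)oxy]phenyl}propane-1,3-dione | CC(C)=CCc1cc(C(=O)CC(=O)c2cc3c(cc2O[Si](C(C)C)(C(C)C)C(C)C)OC(C)(C)C=C3)ccc1O[Si](C(C)C)(C(C)C)C(C)C | intermediate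
15 | glyinflanin C | CC(C)=CCc1cc(C(=O)CC(=O)c2cc3c(cc2O)OC(C)(C)C=C3)ccc1O | target

Total step count: 6. Longest linear sequence: 4 steps (1, 2, 5, 6 or 3, 4, 5, 6).

Steps most likely to fail

Step 5. Oxidative addition at the electron-rich, ortho-hindered C–Br bond may be slow. Arylation may also proceed without CO uptake, or a silyl group may move from a phenol oxygen to the enolate. The fallback sets out from 6 and comes back to the route at 14. Bromine–lithium exchange (n-BuLi, THF, −78 °C) gives {2,2-dimethyl-7-[(triisopropylsilyl)oxy]-2H-chromen-6-yl}lithium F1. This is trapped at once with CO2 and acidified to 2,2-dimethyl-7-[(triisopropylsilyl)oxy]-2H-chromene-6-carboxylic acid F2. 1,1'-Carbonyldiimidazole in THF converts the acid into {2,2-dimethyl-7-[(triisopropylsilyl)oxy]-2H-chromen-6-yl}(1H-imidazol-1-yl)methanone F3. The imidazolide acylates enolate 12 (from 10 and NaHMDS, 2.2 equiv, THF, −78 to 0 °C) in a crossed Claisen condensation that passes through 13 and gives 14 after the AcOH quench. The two C–C bonds are then made one after the other, without palladium and without CO gas.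

Step 2. Addition to the aldehyde may be sluggish once the phenoxide has formed, and the o-quinone methide may oligomerise in competition with the electrocyclisation. The fallback sets out from 2 and comes back at 6. Wittig olefination with ethyl (triphenylphosphoranylidene)acetate in N,N-diethylaniline at reflux gives ethyl (2E)-3-{5-bromo-2-hydroxy-4-[(triisopropylsilyl)oxy]phenyl}prop-2-enoate F4. At that temperature F4 isomerises and lactonises to 6-bromo-7-[(triisopropylsilyl)oxy]-2H-chromen-2-one F5. Double 1,2-addition of MeMgBr (excess, THF, 0 °C) opens the lactone to 4-bromo-2-[(1Z)-3-hydroxy-3-methylbut-1-en-1-yl]-5-[(triisopropylsilyl)oxy]phenol F6. Catalytic PPTS in toluene then closes F6 to 6. In this variant the quaternary C2 is built from a lactone carbonyl, and the cis alkene geometry is inherited from the coumarin ring.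

Step 4. The allyl unit may transpose during transmetalation and reductive elimination, so that the bond forms at the tertiary terminus, and coupling beside the bulky silyl ether may be slow. The fallback sets out from 8 and comes back at 10. Stille coupling with allyltributylstannane (Pd(PPh3)4, DMF, 90 °C), in which both allyl termini are equivalent, gives 1-{3-(prop-2-en-1-yl)-4-[(triisopropylsilyl)oxy]phenyl}ethan-1-one F7. Olefin cross-metathesis with excess 2-methylbut-2-ene (second-generation Grubbs catalyst, CH2Cl2, 40 °C) converts the terminal alkene into the prenyl group of 10.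

Further compounds
F1 | step 5 | {2,2-dimethyl-7-[(triisopropylsilyl)oxy]-2H-chromen-6-yl}lithium | [Li]c1cc2c(cc1O[Si](C(C)C)(C(C)C)C(C)C)OC(C)(C)C=C2
F2 | step 5 | 2,2-dimethyl-7-[(triisopropylsilyl)oxy]-2H-chromene-6-carboxylic acid | OC(=O)c1cc2c(cc1O[Si](C(C)C)(C(C)C)C(C)C)OC(C)(C)C=C2
F3 | step 5 | {2,2-dimethyl-7-[(triisopropylsilyl)oxy]-2H-chromen-6-yl}(1H-imidazol-1-yl)methanone | O=C(n1ccnc1)c1cc2c(cc1O[Si](C(C)C)(C(C)C)C(C)C)OC(C)(C)C=C2
F4 | step 2 | ethyl (2E)-3-{5-bromo-2-hydroxy-4-[(triisopropylsilyl)oxy]phenyl}prop-2-enoate | CCOC(=O)/C=C/c1cc(Br)c(O[Si](C(C)C)(C(C)C)C(C)C)cc1O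
F5 | step 2 | 6-bromo-7-[(triisopropylsilyl)oxy]-2H-chromen-2-one | O=C1C=Cc2cc(Br)c(O[Si](C(C)C)(C(C)C)C(C)C)cc2O1
F6 | step 2 | 4-bromo-2-[(1Z)-3-hydroxy-3-methylbut-1-en-1-yl]-5-[(triisopropylsilyl)oxy]phenol | CC(C)(O)/C=C\c1cc(Br)c(O[Si](C(C)C)(C(C)C)C(C)C)cc1O
F7 | step 4 | 1-{3-(prop-2-en-1-yl)-4-[(triisopropylsilyl)oxy]phenyl}ethan-1-one | CC(=O)c1ccc(O[Si](C(C)C)(C(C)C)C(C)C)c(CC=C)c1
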